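- Alpha and eta were both to be read at 8.0 min, so I wanted a way to count what a flask does in a given time.

| setting | noon | spring | winter | alpha | eta |
|---|---|---|---|---|---|
| substrate | 25 mM | 25 mM | 25 mM | 25 mM | 25 mM |
| partner | 34 mM | 38 mM | 63 mM | 28.0 mM | 55.0 mM |
| remark | run made earlier | run made earlier | run made earlier |  |  |
| time |  |  |  | 8.0 min | 8.0 min |

- noon (time / min: substrate / %, target / %): 0.500: 99.7, 0.5; 1.33: 97.6, 2.4; 2.50: 94.1, 6.3; 4.00: 82.6, 16.9; 6.00: 60.1, 39.6
- spring (time / min: substrate / %, target / %): 1.00: 98.3, 2.4; 2.50: 91.9, 8.7; 3.00: 88.2, 12.5; 5.00: 62.6, 37.0; 6.00: 50.1, 50.3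
- winter (time / min: substrate / %, target / %): 1.00: 96.2, 3.4; 2.50: 70.4, 29.9; 3.00: 56.0, 44.8; 5.00: 15.4, 84.8; 6.00: 7.2, 92.4

(each reading ± 0.5 percentage points)

- which of these there is most of at the end, counted by the substrate in it, alpha (target / substrate)
- which of these there is most of at the end, counted by the substrate in it, eta (target / substrate)
- final amount of the leader among these, as a percentage of the substrate charged, in alpha
- final amount of the leader among these, as a percentage of the substrate charged, in eta



- In the earlier runs substrate plus target stayed near the charge and the curves started slowly and then sped up. I therefore took target to help make itself (autocatalysis), with one partner used per target, and I followed the ratio of target to substrate.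
- In noon, from 4.00 min to 6.00 min, that ratio rose from 0.205 to 0.659, which is 1.69 doublings. Free c(partner), taken as charge less target made, averaged 26.9 mM.
- So one doubling in noon read 31.9 mM·min; I called this the doubling dose, free c(partner) times minutes per doubling of the ratio. Winter, from 2.50 min to 5.00 min, read 32.9 mM·min.
- Scaling noon's first 4.00 min by charge, I put alpha at noon's ratio of 0.205 at 4.86 min, which left 3.14 min.
- With noon's mean target, I took alpha's c(partner) as 20.9 mM, which reckoned to target 46.1%.
- That mean was the weak link, since it belonged to noon. Redone with alpha's own reckoned mean, c(partner) came to 20.1 mM, so I reckoned target in alpha at 44.7% and substrate ahead at 55.3%.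
- The same scaling put eta at noon's ratio at 2.47 min. Assuming target in eta climbed from there to about the full charge, I took its mean c(partner) as 40.4 mM, so I reckoned target ahead in eta at 96.3%.
- The forecast, reading the runs as “autocatalytic on top of a slow background reaction”, put substrate ahead in alpha at 65% (57% to 73%), higher than my figure, and target ahead in eta at 94% (90% to 97%).
- The flasks gave substrate at 59.0% in alpha and target at 94.5% in eta.

    substrate + partner + target → 2 target (k = 18.0 L² mol⁻² s⁻¹)
    substrate + partner → target (k = 0.00410 L mol⁻¹ s⁻¹)
    partner ⇌ dormant form (K = 1.00, k = 9.30 × 10⁻⁴ s⁻¹)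

- In alpha, from 4.00 min to 8.00 min, the step with target ran while partner fell from 73.1% to 38.6% of its charge and dormant form rose from 4.86 mM to 6.96 mM; charge less target comes to 63.4%. Over that stretch alpha made 2.53 doublings, each on a dose of 24.7 mM·min by the mean of those two partner amounts. Carrying 31.9 mM·min on with the flask's own partner, I reckoned target for the same alpha flask read at 15 min at 67.7%, and that flask held 70.1%.

The data are calculated with constants of no real substance; noise was put on by code.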